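**Retrosynthetic overview**

1. The trans-diaxial 4a,5-diol is read as the hydrolysis product of the α-epoxide of a tetrasubstituted C4a=C5 alkene; with the C3=C4 enone bond installed late, ring B is then a cyclohexene.
2. Key disconnection: that cyclohexene is the [4+2] adduct of the semicyclic diene C6=C5–C4a=C8a (isopropenyl on the 2-methylcyclohexenyl ring A, 17) and 2-bromoacrolein (C7=C8), forming C6–C7 and C8–C8a. The enabling feature is the methyl-bearing quaternary C8a sitting in ring B between the Br-bearing C8 and the oxygenated pair C4a/C5, which marks the diene's central C=C.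
3. Diene 17 comes from de-aromatised ring A: dimethoxyarene → quinone → isopropenyl p-quinol acetate → conjugate reduction of C3=C4 → reductive elimination.
4. The bromocyclopentyl arene comes from asymmetric conjugate addition (sets C1'), gem-dimethylation, then ketone → vinyl bromide → hydrogen-atom-transfer hydrogenation (sets C3').
5. Ring order: cyclopentane (from 3-methylcyclopentenone) → ring A (arene, then de-aromatised) → ring B (Diels–Alder) → epoxide/diol.

Key step: step 11

Remark: locants C1–C8a are those of the target's naphthalen-2(1H)-one core (C1 CH2, C2 C=O, C3 C–cyclopentyl, C4 =CH, C4a C–OH, C5 C(CH3)OH, C6 and C7 CH2, C8 CHBr, C8a C–CH3); cyclopentyl atoms are primed; R* = (1R,3R)-3-bromo-1,2,2-trimethylcyclopentyl.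
Remark: centres that are formed unselectively and erased later (quinol carbon in 14–16, C3 in 16–23, C8 in 19–22) are left undefined in the SMILES.
Assumption: the antipode of each chiral catalyst (steps 1 and 11) is chosen by its established induction model; both antipodes are available.

**Route**

Step 1
Reactants: 1 1-bromo-2,5-dimethoxy-4-methylbenzene; 2 3-methylcyclopent-2-en-1-one
Product: 5 (S)-3-(2,5-dimethoxy-4-methylphenyl)-3-methylcyclopentan-1-one, via aryllithium 3 (not isolated), via arylaluminium 4 (not isolated)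
Conditions: 1, n-BuLi, THF, −78 °C; Me2AlCl, −78 °C→rt; then 2, Cu(OTf)2 (5 mol %), chiral sulfonate-NHC–Ag complex (2.5 mol %), THF, −78→−30 °C; aq. Rochelle salt
Reagents that add atoms: none
Why: Cu–NHC-catalysed asymmetric conjugate addition of an aryl(dimethyl)aluminium to a β-methyl cyclopentenone should transfer the aryl group to one enone face under ligand control and set the aryl-bearing quaternary carbon (the later C1') as (S).

Step 2
Reactants: 5 (S)-3-(2,5-dimethoxy-4-methylphenyl)-3-methylcyclopentan-1-one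
Product: 7 (R)-4-(2,5-dimethoxy-4-methylphenyl)-4-methylcyclopent-2-en-1-one, via silyl enol ether 6 (not isolated)
Conditions: LDA, TMSCl, THF, −78 °C; then Pd(OAc)2 (1.05 equiv), MeCN, rt
Reagents that add atoms: none
Why: Saegusa–Ito oxidation; kinetic deprotonation occurs on the CH2 remote from the quaternary carbon, and β-hydride elimination is only possible on that side, so a single enone should form.

Step 3
Reactants: 7 (R)-4-(2,5-dimethoxy-4-methylphenyl)-4-methylcyclopent-2-en-1-one
Product: 8 (R)-4-(2,5-dimethoxy-4-methylphenyl)-4,5,5-trimethylcyclopent-2-en-1-one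
Conditions: NaH (2.5 equiv), MeI (3 equiv), DME, 0 °C→rt
Reagents that add atoms: iodomethane (CI)
Why: Enolate alkylation; C5 is the only enolisable position, so double methylation via the cross-conjugated dienolate should install the gem-dimethyl group next to the quaternary carbon.

Step 4
Reactants: 8 (R)-4-(2,5-dimethoxy-4-methylphenyl)-4,5,5-trimethylcyclopent-2-en-1-one
Product: 9 (R)-3-(2,5-dimethoxy-4-methylphenyl)-2,2,3-trimethylcyclopentan-1-one
Conditions: H2 (1 atm), 10 % Pd/C, EtOAc, rt
Reagents that add atoms: none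
Why: Catalytic hydrogenation of the enone C=C; no stereocentre is formed.

Step 5
Reactants: 9 (R)-3-(2,5-dimethoxy-4-methylphenyl)-2,2,3-trimethylcyclopentan-1-one
Product: 10 1-[(1R)-3-bromo-1,2,2-trimethylcyclopent-3-en-1-yl]-2,5-dimethoxy-4-methylbenzene
Conditions: (PhO)3P, Br2, CH2Cl2, −60 °C; then 9, Et3N, −60 °C→rt
Reagents that add atoms: bromine (BrBr)
Why: Ketone-to-vinyl-bromide conversion with the preformed triphenyl phosphite–bromine reagent; the ketone can enolise only toward C4', and preforming the reagent should spare the electron-rich arene.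

Step 6
Reactants: 10 1-[(1R)-3-bromo-1,2,2-trimethylcyclopent-3-en-1-yl]-2,5-dimethoxy-4-methylbenzene
Product: 11 1-[(1R,3R)-3-bromo-1,2,2-trimethylcyclopentyl]-2,5-dimethoxy-4-methylbenzene
Conditions: Mn(dpm)3 (10 mol %), PhSiH3, t-BuOOH, i-PrOH, rt
Reagents that add atoms: none
Why: Metal-hydride hydrogen-atom-transfer hydrogenation, which reduces haloalkenes without hydrodehalogenation; H adds to C4' to give the α-bromo radical at C3', and the second H should arrive on the face opposite the aryl group on C1', placing Br cis to the aryl ring (3'R).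

Step 7
Reactants: 11 1-[(1R,3R)-3-bromo-1,2,2-trimethylcyclopentyl]-2,5-dimethoxy-4-methylbenzene
Product: 12 2-[(1R,3R)-3-bromo-1,2,2-trimethylcyclopentyl]-5-methylcyclohexa-2,5-diene-1,4-dione
Conditions: CAN (2.5 equiv), MeCN–H2O, 0 °C
Reagents that add atoms: water (O)
Why: Oxidative demethylation of a 1,4-dimethoxyarene to the p-quinone, which de-aromatises ring A; the hindered secondary bromide should be inert.

Step 8
Reactants: 12 2-[(1R,3R)-3-bromo-1,2,2-trimethylcyclopentyl]-5-methylcyclohexa-2,5-diene-1,4-dione; 13 isopropenylmagnesium bromide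
Product: 15 5-[(1R,3R)-3-bromo-1,2,2-trimethylcyclopentyl]-2-methyl-4-oxo-1-(prop-1-en-2-yl)cyclohexa-2,5-dien-1-yl acetate (both C1 epimers), via magnesium alkoxide 14 (not isolated)
Conditions: 13, LaCl3·2LiCl, THF, −78 °C; then Ac2O, −78→0 °C
Reagents that add atoms: acetic anhydride (CC(=O)OC(C)=O)
Why: 1,2-Addition to the quinone carbonyl flanked by CH and C–CH3 (the other carbonyl is shielded by the tertiary cyclopentyl group), then O-acylation of the tertiary alkoxide to the p-quinol acetate; the new centre is unselective but is destroyed in step 10.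

Step 9
Reactants: 15 5-[(1R,3R)-3-bromo-1,2,2-trimethylcyclopentyl]-2-methyl-4-oxo-1-(prop-1-en-2-yl)cyclohexa-2,5-dien-1-yl acetate
Product: 16 5-[(1R,3R)-3-bromo-1,2,2-trimethylcyclopentyl]-2-methyl-4-oxo-1-(prop-1-en-2-yl)cyclohex-2-en-1-yl acetate (diastereomer mixture)
Conditions: [(Ph3P)CuH]6, benzene, H2O (few equiv), rt
Reagents that add atoms: none
Why: Copper hydride conjugate reduction; hydride should add to the β-CH of the cyclopentyl-bearing enone arm rather than to the β-C(CH3) arm, and the new α-centre (later C3) is erased in step 14.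

Step 10
Reactants: 16 5-[(1R,3R)-3-bromo-1,2,2-trimethylcyclopentyl]-2-methyl-4-oxo-1-(prop-1-en-2-yl)cyclohex-2-en-1-yl acetate
Product: 17 6-[(1R,3R)-3-bromo-1,2,2-trimethylcyclopentyl]-3-methyl-4-(prop-1-en-2-yl)cyclohex-3-en-1-one (C6 epimers)
Conditions: SmI2 (2.2 equiv), THF–MeOH, −78 °C; used directly
Reagents that add atoms: none
Why: SmI2 reductive elimination of a γ-acetoxy enone (two-electron reduction, loss of acetate from the β-carbanion) followed by kinetic α-protonation of the dienolate should give the deconjugated ketone, whose ring alkene and isopropenyl group form the diene.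

Step 11
Reactants: 17 6-[(1R,3R)-3-bromo-1,2,2-trimethylcyclopentyl]-3-methyl-4-(prop-1-en-2-yl)cyclohex-3-en-1-one; 18 2-bromoprop-2-enal
Product: 19 (8aS)-8-bromo-8-formyl-3-R*-5,8a-dimethyl-3,4,6,7,8,8a-hexahydronaphthalen-2(1H)-one
Conditions: 18 (2 equiv), chiral oxazaborolidinium triflimide (o-tolyl oxazaborolidine from diphenylprolinol + Tf2NH, 20 mol %), CH2Cl2, −78→−40 °C
Reagents that add atoms: none
Why: Mechanism: the cationic oxazaborolidinium binds the formyl oxygen of 18 and the diene adds in a concerted but strongly asynchronous [4+2], the unsubstituted terminus C6 bonding first to the β-carbon C7 while positive charge builds on the C5–C4a–C8a allyl unit, before the tetrasubstituted terminus C8a closes onto C8. Closest known reaction type: the oxazaborolidinium-catalysed enantioselective Diels–Alder reaction of 2-bromoacrolein, together with Diels–Alder reactions of 2-methyl-1-vinylcyclohexenes that create an angular methyl group. Ring B is closed as a six-membered ring by suprafacial [π4s+π2s] cycloaddition (C6–C7 intermolecular bond plus C8–C8a ring-closing bond), leaving the tetrasubstituted C4a=C5 alkene that later becomes the diol. C8a is set by the catalyst (shielded face of the bound dienophile combined with the exo-formyl approach) and so should not depend on the distant cyclopentyl centres; C8 need not be controlled because it is reset in step 13. The step needs "ortho" regioselectivity (C8 next to C8a), secured by the largest HOMO coefficient at the CH2 terminus C6 of the 2-methyl-4,4-dialkyl diene, and periselectivity, secured because the isopropenyl/ring-alkene pair is the only conjugated diene; keeping C3–C4 saturated stops the diene from tautomerising to a phenol.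

Step 12
Reactants: 19 (8aS)-8-bromo-8-formyl-3-R*-5,8a-dimethyl-3,4,6,7,8,8a-hexahydronaphthalen-2(1H)-one
Product: 20 (8aS)-8-bromo-3-R*-5,8a-dimethyl-2-oxo-1,2,3,4,6,7,8,8a-octahydronaphthalene-8-carboxylic acid
Conditions: NaClO2, NaH2PO4, 2-methyl-2-butene, t-BuOH–H2O, 0 °C→rt
Reagents that add atoms: sodium chlorite ([Na+].[O-]Cl=O)
Why: Pinnick oxidation of a non-enolisable aldehyde; the hypochlorite scavenger should protect the tetrasubstituted alkene.

Step 13
Reactants: 20 (8aS)-8-bromo-3-R*-5,8a-dimethyl-2-oxo-1,2,3,4,6,7,8,8a-octahydronaphthalene-8-carboxylic acid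
Product: 23 (8S,8aS)-8-bromo-3-R*-5,8a-dimethyl-3,4,6,7,8,8a-hexahydronaphthalen-2(1H)-one, via acyl chloride 21 (not isolated), via thiohydroxamate ester 22 (not isolated)
Conditions: (COCl)2, DMF (cat.), CH2Cl2, 0 °C; then sodium 2-thioxopyridin-1(2H)-olate, DMAP (cat.), t-BuSH, benzene, hν (W lamp), rt
Reagents that add atoms: none
Why: Barton reductive decarboxylation; the planar α-bromo radical at C8 should take H from the thiol on the face anti to the pseudo-axial 8a-methyl (axial delivery), so Br ends equatorial and cis to that methyl (8S) whatever the C8 configuration of 19.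

Step 14
Reactants: 23 (8S,8aS)-8-bromo-3-R*-5,8a-dimethyl-3,4,6,7,8,8a-hexahydronaphthalen-2(1H)-one
Product: 24 (8S,8aS)-8-bromo-3-R*-5,8a-dimethyl-6,7,8,8a-tetrahydronaphthalen-2(1H)-one
Conditions: IBX (2 equiv), DMSO–fluorobenzene, 70 °C
Reagents that add atoms: none
Why: IBX dehydrogenation of a ketone via its enol; C8a is quaternary, so only the C3–C4 bond can be desaturated, the allylic C4–H is activated, and the linear dienone is stabilised by conjugation with C4a=C5; the C3 epimer mixture converges here.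

Step 15
Reactants: 24 (8S,8aS)-8-bromo-3-R*-5,8a-dimethyl-6,7,8,8a-tetrahydronaphthalen-2(1H)-one
Product: 26 (4aR,5R,8S,8aS)-8-bromo-3-[(1R,3R)-3-bromo-1,2,2-trimethylcyclopentyl]-4a,5-dihydroxy-5,8a-dimethyl-4a,5,6,7,8,8a-hexahydronaphthalen-2(1H)-one, via epoxide 25 (not isolated)
Conditions: mCPBA, NaHCO3, CH2Cl2, 0 °C; then 1 M HClO4, THF–H2O, 0 °C→rt
Reagents that add atoms: 3-chloroperbenzoic acid (OOC(=O)c1cccc(Cl)c1); water (O)
Why: Peracid epoxidation of the electron-rich γ,δ-alkene of the dienone from the face anti to the 8a-methyl, then acid-catalysed trans-diaxial (Fürst–Plattner) opening by water at the tertiary, non-allylic C5 with inversion while the C4a–O bond is kept; this should give 4a-OH trans to the 8a-methyl and 5-OH trans to 4a-OH.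

**Compound list**

1 | 1-bromo-2,5-dimethoxy-4-methylbenzene | COc1cc(Br)c(OC)cc1C | starting material
2 | 3-methylcyclopent-2-en-1-one | CC1=CC(=O)CC1 | starting material
3 | (2,5-dimethoxy-4-methylphenyl)lithium | [Li]c1cc(OC)c(C)cc1OC | intermediate
4 | (2,5-dimethoxy-4-methylphenyl)dimethylaluminium | C[Al](C)c1cc(OC)c(C)cc1OC | intermediate
5 | (S)-3-(2,5-dimethoxy-4-methylphenyl)-3-methylcyclopentan-1-one | C1C(=O)CC[C@]1(C)c1cc(OC)c(C)cc1OC | intermediate
6 | (S)-{[4-(2,5-dimethoxy-4-methylphenyl)-4-methylcyclopent-1-en-1-yl]oxy}trimethylsilane | C1C(O[Si](C)(C)C)=CC[C@]1(C)c1cc(OC)c(C)cc1OC | intermediate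
7 | (R)-4-(2,5-dimethoxy-4-methylphenyl)-4-methylcyclopent-2-en-1-one | C1C(=O)C=C[C@]1(C)c1cc(OC)c(C)cc1OC | intermediate
8 | (R)-4-(2,5-dimethoxy-4-methylphenyl)-4,5,5-trimethylcyclopent-2-en-1-one | CC1(C)C(=O)C=C[C@]1(C)c1cc(OC)c(C)cc1OC | intermediate
9 | (R)-3-(2,5-dimethoxy-4-methylphenyl)-2,2,3-trimethylcyclopentan-1-one | CC1(C)C(=O)CC[C@]1(C)c1cc(OC)c(C)cc1OC | intermediate
10 | 1-[(1R)-3-bromo-1,2,2-trimethylcyclopent-3-en-1-yl]-2,5-dimethoxy-4-methylbenzene | CC1(C)C(Br)=CC[C@]1(C)c1cc(OC)c(C)cc1OC | intermediate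
11 | 1-[(1R,3R)-3-bromo-1,2,2-trimethylcyclopentyl]-2,5-dimethoxy-4-methylbenzene | CC1(C)[C@H](Br)CC[C@]1(C)c1cc(OC)c(C)cc1OC | intermediate
12 | 2-[(1R,3R)-3-bromo-1,2,2-trimethylcyclopentyl]-5-methylcyclohexa-2,5-diene-1,4-dione | CC1(C)[C@H](Br)CC[C@]1(C)C1=CC(=O)C(C)=CC1=O | intermediate
13 | isopropenylmagnesium bromide (prop-1-en-2-ylmagnesium bromide) | CC(=C)[Mg]Br | starting material
14 | bromomagnesium 5-[(1R,3R)-3-bromo-1,2,2-trimethylcyclopentyl]-2-methyl-4-oxo-1-(prop-1-en-2-yl)cyclohexa-2,5-dien-1-olate (both C1 epimers) | CC1(C)[C@H](Br)CC[C@]1(C)C1=CC(O[Mg]Br)(C(C)=C)C(C)=CC1=O | intermediate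
15 | 5-[(1R,3R)-3-bromo-1,2,2-trimethylcyclopentyl]-2-methyl-4-oxo-1-(prop-1-en-2-yl)cyclohexa-2,5-dien-1-yl acetate (both C1 epimers) | CC1(C)[C@H](Br)CC[C@]1(C)C1=CC(OC(C)=O)(C(C)=C)C(C)=CC1=O | intermediate
16 | 5-[(1R,3R)-3-bromo-1,2,2-trimethylcyclopentyl]-2-methyl-4-oxo-1-(prop-1-en-2-yl)cyclohex-2-en-1-yl acetate (diastereomer mixture) | CC1(C)[C@H](Br)CC[C@]1(C)C1CC(OC(C)=O)(C(C)=C)C(C)=CC1=O | intermediate
17 | 6-[(1R,3R)-3-bromo-1,2,2-trimethylcyclopentyl]-3-methyl-4-(prop-1-en-2-yl)cyclohex-3-en-1-one (C6 epimers) | CC1(C)[C@H](Br)CC[C@]1(C)C1CC(C(C)=C)=C(C)CC1=O | intermediate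
18 | 2-bromoprop-2-enal (2-bromoacrolein) | C=C(Br)C=O | starting material
19 | (8aS)-8-bromo-8-formyl-3-R*-5,8a-dimethyl-3,4,6,7,8,8a-hexahydronaphthalen-2(1H)-one (C3 and C8 epimers) | CC1(C)[C@H](Br)CC[C@]1(C)C1CC2=C(C)CCC(Br)(C=O)[C@@]2(C)CC1=O | intermediate
20 | (8aS)-8-bromo-3-R*-5,8a-dimethyl-2-oxo-1,2,3,4,6,7,8,8a-octahydronaphthalene-8-carboxylic acid | CC1(C)[C@H](Br)CC[C@]1(C)C1CC2=C(C)CCC(Br)(C(O)=O)[C@@]2(C)CC1=O | intermediate
21 | acyl chloride of 20 | CC1(C)[C@H](Br)CC[C@]1(C)C1CC2=C(C)CCC(Br)(C(Cl)=O)[C@@]2(C)CC1=O | intermediate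
22 | 2-thioxopyridin-1(2H)-yl ester of 20 | CC1(C)[C@H](Br)CC[C@]1(C)C1CC2=C(C)CCC(Br)(C(=O)ON3C=CC=CC3=S)[C@@]2(C)CC1=O | intermediate
23 | (8S,8aS)-8-bromo-3-R*-5,8a-dimethyl-3,4,6,7,8,8a-hexahydronaphthalen-2(1H)-one (C3 epimers) | CC1(C)[C@H](Br)CC[C@]1(C)C1CC2=C(C)CC[C@H](Br)[C@@]2(C)CC1=O | intermediate
24 | (8S,8aS)-8-bromo-3-R*-5,8a-dimethyl-6,7,8,8a-tetrahydronaphthalen-2(1H)-one | CC1(C)[C@H](Br)CC[C@]1(C)C1=CC2=C(C)CC[C@H](Br)[C@@]2(C)CC1=O | intermediate
25 | (4aR,5S,8S,8aS)-4a,5-epoxide of 24 (oxygen anti to the 8a-methyl) | CC1(C)[C@H](Br)CC[C@]1(C)C1=C[C@@]23O[C@@]3(C)CC[C@H](Br)[C@@]2(C)CC1=O | intermediate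
26 | (4aR,5R,8S,8aS)-8-bromo-3-[(1R,3R)-3-bromo-1,2,2-trimethylcyclopentyl]-4a,5-dihydroxy-5,8a-dimethyl-4a,5,6,7,8,8a-hexahydronaphthalen-2(1H)-one | CC1(C)[C@H](Br)CC[C@]1(C)C1=C[C@]2(O)[C@](C)(O)CC[C@H](Br)[C@@]2(C)CC1=O | target

**Step count and risks**

Total steps: 15. Longest linear sequence: 15 steps (from 1 and 2).

Steps most likely to fail:

1. Step 11. The cycloaddition at the hindered diene terminus, which carries an inward-pointing methyl group, may be slow. The strong Lewis acid could then isomerise the β,γ-unsaturated ketone into conjugation (destroying the diene) or polymerise the dienophile, and catalyst control of the diene face could erode. Fallback, setting out from 17: the diene is combined with tert-butyl 2-bromoacrylate without any Lewis acid under high pressure (about 12 kbar, CH2Cl2, 30–40 °C, radical inhibitor). This should give the tert-butyl ester of the cycloadduct F1 as both ring-B series. Trifluoroacetic acid then cleaves the ester, and the route is rejoined at acid 20 (step 12 is not needed). The two 8a-epimeric series are diastereomers because of the cyclopentyl centres and would be separated by chromatography at 20 or 23.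

2. Step 6. Hydrogen-atom delivery to the α-bromo radical may occur with poor or reversed facial selectivity (C3' epimer), or with the other regiochemistry, which would lead to loss of bromine by β-scission. Fallback, setting out from 9: the same facial bias that would spoil step 6 makes hydride attack the ketone from the aryl face. L-Selectride (THF, −78 °C) should then give the alcohol with OH anti to the aryl group, (1S,3S)-3-(2,5-dimethoxy-4-methylphenyl)-2,2,3-trimethylcyclopentan-1-ol F2. Appel bromination (CBr4, PPh3, 2,6-lutidine, toluene, 60 °C) with SN2 inversion rejoins the route at 11.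

3. Step 14. Enolisation toward the congested C3 may be sluggish, leading to incomplete conversion or over-oxidation to a trienone. Fallback, setting out from 23: equilibrating silylation (TMSOTf, Et3N, CH2Cl2, 0 °C) should give the silyl enol ethers including the Δ2,3 isomer, trimethyl{[(8S,8aS)-8-bromo-3-R*-5,8a-dimethyl-1,4,6,7,8,8a-hexahydronaphthalen-2-yl]oxy}silane F3. Saegusa–Ito oxidation (Pd(OAc)2, MeCN–DMSO) rejoins the route at 24. Only F3 can undergo β-hydride elimination; the Δ1,2 isomer returns 23 for recycling.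

**Further compounds**

F1 | step 11 | tert-butyl (8aS)-8-bromo-3-R*-5,8a-dimethyl-2-oxo-1,2,3,4,6,7,8,8a-octahydronaphthalene-8-carboxylate (formed together with its 8a-epimeric series) | CC1(C)[C@H](Br)CC[C@]1(C)C1CC2=C(C)CCC(Br)(C(=O)OC(C)(C)C)[C@@]2(C)CC1=O
F2 | step 6 | (1S,3S)-3-(2,5-dimethoxy-4-methylphenyl)-2,2,3-trimethylcyclopentan-1-ol | CC1(C)[C@@H](O)CC[C@]1(C)c1cc(OC)c(C)cc1OC
F3 | step 14 | trimethyl{[(8S,8aS)-8-bromo-3-R*-5,8a-dimethyl-1,4,6,7,8,8a-hexahydronaphthalen-2-yl]oxy}silane | CC1(C)[C@H](Br)CC[C@]1(C)C=1CC2=C(C)CC[C@H](Br)[C@@]2(C)CC=1O[Si](C)(C)C
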